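Remark: abietane numbering (C1–C20) is used for the tricyclic compounds and for the matching atoms of their open-chain precursors. The zinc reagent 7 and the phosphonate 17 are taken as commercial. O20 is carried as a TBDPS ether and C19 as an ethyl ester; both groups are lost before the target.

## Analysis of the target

- **Skeleton.** Target 28 is an abietane. Ring C is a fully substituted 1,4-benzoquinone with carbonyls at C11 and C14, an acetoxy group on C12 and isopropyl on C13. Ring B holds a C6=C7 alkene conjugated with the quinone. Ring A is a cyclohexane in which C4 (methyl C18, carboxyl C19) and C10 (oxymethylene C20) are bridged by the δ-lactone C19(=O)–O–C20.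
- **Stereocentres.** C4 (S), C5 (R) and C10 (R) are contiguous. The lactone forces C19 and C20 to be syn-axial on ring A, and H5 is anti to C20, so the A/B junction is of the trans type.
- **Sensitive groups.** The enol acetate of the hydroxyquinone is a vinylogous anhydride and falls to nucleophiles. The ene-quinone is an electrophile and makes H5 vinylogously acidic, so base can epimerise C5. The lactone opens in strong base.
- **Difficulty.** Two quaternary carbons flank C5, each carrying an oxidised one-carbon substituent on the same face of ring A. They sit next to a hexasubstituted ring C with three non-equivalent oxygens.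
- **Feature used.** Ring A contains a diene unit C10–C1–C2–C3 and a dienophile unit C4–C5. The atoms C6–C7–C8–C9 of ring B join C5 to C10 through the arene. Ring A can therefore be made as a cyclohexene by an intramolecular [4+2] reaction that forms C5–C10 and C3–C4 and closes ring B in the same event.
- **Consequence.** The addition is suprafacial, so the C4=C5 geometry becomes the C4/C5 relationship and the fusion mode becomes the C5/C10 relationship. The whole triad comes from one transition state. Ring C is best carried as an 11,12,14-trimethoxyarene and oxidised at the end.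

## Retrosynthetic reasoning

**Ring C end game (28 ⇒ 27 ⇒ 26 ⇒ 25).** The acetyl–O12 bond is cut first, giving hydroxyquinone 27. Its C12 hydroxyl is traced to the vinylogous methyl ester 26, and the quinone of 26 to the trimethoxyarene 25 by oxidative loss of the para-related C11 and C14 methyl ethers. Neither the quinone nor the enol acetate would survive organometallic or Lewis acid steps, so they are made last; the forward steps must leave the lactone, the C6=C7 alkene and C5 untouched.

**C6=C7 (25 ⇒ 24).** The alkene is taken back to the saturated C6–C7 unit of 24, because ring B leaves the cycloaddition saturated. The forward reaction is a benzylic dehydrogenation; it cannot run on to a naphthalene because C10 is quaternary.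

**Lactone C–O bond and C1–C2 (24 ⇒ 22 ⇒ 21).** The O–C19 acyl bond is cut to the C20 silyl ether and C19 ethyl ester of 22. The saturated C1–C2 bond of 22 is the hydrogenated form of the alkene in 21 that the diene leaves behind. Lactonisation needs C19 and C20 cis and so also proves the relative configuration.

**C5–C10 and C3–C4 (21 ⇒ 20).** Both bonds of ring A are cut in a retro-[4+2] sense to the achiral triene 20. This is the only disconnection that removes both quaternary centres, C5 and two rings at once. The enoate must be Z, so that C19 is cis to C6. The diene must carry the arene trans to the vinyl group (the Z isomer by the sequence rule). The forward reaction has to pass through the trans-fused mode and choose one enantioface.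

**C1–C2 (20 ⇒ 18 + 19).** The diene is cut between C1 and C2 to vinyl iodide 18 and vinylboronate 19. The labile diene, which can undergo a 1,5-hydrogen shift and is acid-sensitive, then appears only one step before it is used. The coupling runs with retention.

**C4=C5 (18 ⇒ 16 + 17, then 16 ⇐ 15 ⇐ 14).** The enoate is cut to aldehyde 16 and the bis(trifluoroethyl) phosphonate 17. An ordinary dialkyl phosphonopropionate would give the E-enoate and so place C19 trans to C20. The aldehyde comes from the dioxolane 15, and 15 from alcohol 14 by silylation.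

**C9–C10 and C1–I (14 ⇒ 9 + 10).** The arene–C10 bond is cut to aryl bromide 9 and propargyl alcohol 10. Anti-carbomagnesiation through a magnesium chelate, then iodination, sets the aryl group trans to iodine. Olefination of an aryl ketone with an allyl ylide would not control this geometry.

**C9–Br and C7–C8 (9 ⇒ 8 ⇒ 6 + 7).** Bromine at C9 goes in at the last free ring position of 8. The three-carbon arm is joined at C7–C8 from bromide 6 and zinc reagent 7, which carries C5 as a masked aldehyde.

**C8–Br and C13–C15 (6 ⇒ 5 ⇒ 4 ⇒ 1 + 2).** The first bromination uses the inherent preference of 5 for substitution para to a methoxy group. The isopropyl group is cut at C13–C15 to the aryllithium 3, formed from 1 between its two flanking methoxy groups, and acetone 2; the benzylic hydroxyl of 4 is then removed.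

## Alternatives that were turned down

**Alternative 1:** Ring C is removed as a whole, cutting C9–C11 and C8–C14.
- **Forward key step.** The C9 dienylmagnesium reagent, made from dienyl iodide A3 by halogen–magnesium exchange, adds to the ketone-like carbonyl of cyclobutenedione A2. On heating, the resulting dienyl-hydroxycyclobutenone opens to a dienylketene, which electrocyclises and tautomerises to hydroquinone A1.
- **For.** Ring C arrives fully substituted with O12 already set apart as an isopropyl ether. No hexasubstituted arene has to be built. The C6=C7 alkene is already present in A3, so no benzylic dehydrogenation is needed. The route is convergent.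
- **Against.** All three stereocentres, both quaternary carbons and the lactone must already be in A3, so the hardest part of the target is untouched. Making A3 needs its own ring A construction. Metalation of A3 must also outrun attack on its lactone.
- **Comparison.** This alternative is stronger at the quinone end. The chosen strategy instead creates the C4/C5/C10 triad and two rings in one step from an open chain, and is shorter overall.

**Alternative 2:** The C10–C20 bond is cut.
- **Forward key step.** A dirhodium carboxylate catalyst decomposes diazoketone A5, and the carbenoid inserts into the tertiary benzylic C10–H bond with retention. This gives the bridged cyclopentanone A4, whose C19–C20 bond is later cleaved with oxygen insertion.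
- **For.** Five-membered-ring C–H insertion is dependable, and the bridge can only form cis, so the C19/C20 relationship is certain.
- **Against.**
  - A5 already needs the trans-fused tricycle with the axial C19 carboxyl in enantiopure form.
  - C2–H (axial) and C6–H lie at the same distance from the carbenoid and compete with C10–H.
  - A Baeyer–Villiger oxidation of A4 would move the quaternary C4, not the C20 methylene, and give the isomeric lactone. The C19–O–C20 connectivity therefore needs a detour of several steps.
- **Comparison.** This alternative is stronger on the certainty of the cis C19/C20 relationship. The chosen strategy has C20 at its final oxidation level from the start and sets the three centres together in fewer steps.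

**Alternative 3:** C1–C10 and C5–C10 are cut.
- **Forward key step.** The enolate of arylacetate A7 is alkylated by the iodide of A8. The new enolate then closes ring A by Michael addition to the enoate of A8, giving A6. Ring B would follow by Friedel–Crafts acylation at C8.
- **For.** Only enolate chemistry is used. The arene needs just five substituents. The C7 ketone from the later acylation would be a natural handle for the C6=C7 alkene.
- **Against.**
  - C4 in A6 is a prochiral geminal diester, and one of its esters must later be reduced to the C18 methyl group over several steps.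
  - C20 arrives as an ester and must be reduced beside the other ester groups.
  - The C5/C10 relationship is set in the Michael closure without a clear bias, and the absolute configuration needs an external controller.
- **Comparison.** Each step of this alternative is more predictable. The chosen strategy brings C18, C19 and C20 in at their final oxidation levels and links the stereocentres mechanistically.

Key step: step 11

## Route

Step 1
Reactants: 1 1,2,4-trimethoxybenzene; 2 acetone
Product: 4 2-(2,3,6-trimethoxyphenyl)propan-2-ol, via (2,3,6-trimethoxyphenyl)lithium 3 (not isolated)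
Conditions: n-BuLi, THF, 0 → 25 °C; then 2, −78 → 25 °C
Reagents that add atoms: none
Why: Directed ortho-metalation removes the proton between the two flanking methoxy groups (future C13), which is the most acidic and doubly coordinated; the aryllithium then adds 1,2 to acetone.

Step 2
Reactants: 4 2-(2,3,6-trimethoxyphenyl)propan-2-ol
Product: 5 2-isopropyl-1,3,4-trimethoxybenzene
Conditions: Et3SiH, CF3CO2H, CH2Cl2, 0 → 25 °C
Reagents that add atoms: none
Why: Ionic hydrogenation: acid ionises the tertiary benzylic alcohol to a cation stabilised by two ortho methoxy groups, and the silane delivers hydride.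

Step 3
Reactants: 5 2-isopropyl-1,3,4-trimethoxybenzene
Product: 6 1-bromo-3-isopropyl-2,4,5-trimethoxybenzene (bromine on future C8)
Conditions: N-bromosuccinimide, MeCN, 0 → 25 °C
Reagents that add atoms: N-bromosuccinimide, O=C1CCC(=O)N1Br
Why: Electrophilic aromatic bromination; of the two free positions, the one para to the C12 methoxy group and ortho to the C14 methoxy group should be the more activated, the other being para only to the alkyl group.

Step 4
Reactants: 6 1-bromo-3-isopropyl-2,4,5-trimethoxybenzene; 7 [2-(1,3-dioxolan-2-yl)ethyl]zinc bromide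
Product: 8 2-[2-(3-isopropyl-2,4,5-trimethoxyphenyl)ethyl]-1,3-dioxolane
Conditions: Pd(OAc)2 (2 mol%), SPhos (4 mol%), THF, 50 °C
Reagents that add atoms: none
Why: Negishi coupling of a primary alkylzinc halide with an electron-rich aryl bromide that has only one ortho substituent; the acetal is inert to the organozinc and brings in C5–C7 with C5 as a masked aldehyde.

Step 5
Reactants: 8 2-[2-(3-isopropyl-2,4,5-trimethoxyphenyl)ethyl]-1,3-dioxolane
Product: 9 2-[2-(2-bromo-5-isopropyl-3,4,6-trimethoxyphenyl)ethyl]-1,3-dioxolane (bromine on future C9)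
Conditions: N-bromosuccinimide, MeCN, 0 → 25 °C, dark
Reagents that add atoms: N-bromosuccinimide, O=C1CCC(=O)N1Br
Why: Electrophilic bromination at the only remaining ring position, activated by the ortho C11 methoxy group; polar conditions in the dark suppress radical bromination at benzylic and acetal C–H bonds.

Step 6
Reactants: 9 2-[2-(2-bromo-5-isopropyl-3,4,6-trimethoxyphenyl)ethyl]-1,3-dioxolane; 10 prop-2-yn-1-ol
Product: 14 (2Z)-2-{2-[2-(1,3-dioxolan-2-yl)ethyl]-4-isopropyl-3,5,6-trimethoxyphenyl}-3-iodoprop-2-en-1-ol, via aryl Grignard reagent 11 (not isolated), via bromomagnesium propynolate 12 (not isolated), via oxamagnesacycle 13 (not isolated)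
Conditions: 9, Mg, LiCl, THF, 25 °C; 10, EtMgBr (1.0 equiv), THF, 0 °C; combine, CuI (10 mol%), THF, 25 → 45 °C; then I2, THF, −30 → 0 °C
Reagents that add atoms: iodine, II
Why: Copper-catalysed anti-carbomagnesiation of a propargylic alkoxide: the aryl group adds to the alkyne carbon next to the CH2O group, and magnesium ends on the terminal carbon, held cis to CH2O in the five-membered chelate 13. Iodination with retention then places iodine trans to the arene, which fixes the later diene geometry.

Step 7
Reactants: 14 (2Z)-2-aryl-3-iodoprop-2-en-1-ol as above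
Product: 15 tert-butyl{[(2Z)-2-{2-[2-(1,3-dioxolan-2-yl)ethyl]-4-isopropyl-3,5,6-trimethoxyphenyl}-3-iodoprop-2-en-1-yl]oxy}diphenylsilane
Conditions: tert-butyl(chloro)diphenylsilane, imidazole, DMF, 25 °C
Reagents that add atoms: tert-butyl(chloro)diphenylsilane, CC(C)(C)[Si](Cl)(c1ccccc1)c1ccccc1
Why: Silylation of a primary allylic alcohol; the TBDPS ether survives the acid of step 8 and is bulky enough to discourage Lewis acid binding at O20 in step 11.

Step 8
Reactants: 15 TBDPS ether as above
Product: 16 3-{2-[(1Z)-3-(tert-butyldiphenylsilyloxy)-1-iodoprop-1-en-2-yl]-5-isopropyl-3,4,6-trimethoxyphenyl}propanal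
Conditions: 1 M aq. HCl, THF, 25 °C
Reagents that add atoms: water, O
Why: Acid-catalysed acetal hydrolysis; the vinyl iodide and the TBDPS ether tolerate dilute acid, and no diene is present yet.

Step 9
Reactants: 16 aldehyde as above; 17 ethyl 2-[bis(2,2,2-trifluoroethoxy)phosphoryl]propanoate
Product: 18 ethyl (2Z)-5-{2-[(1Z)-3-(tert-butyldiphenylsilyloxy)-1-iodoprop-1-en-2-yl]-5-isopropyl-3,4,6-trimethoxyphenyl}-2-methylpent-2-enoate
Conditions: KN(SiMe3)2, 18-crown-6, THF, −78 °C
Reagents that add atoms: none
Why: Still–Gennari olefination: the electron-poor phosphonate with a dissociated potassium counter-ion eliminates quickly from the kinetic adduct and gives the (Z)-2-methyl enoate, with C19 cis to C6; the vinyl iodide is inert.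

Step 10
Reactants: 18 Z-enoate vinyl iodide as above; 19 4,4,5,5-tetramethyl-2-vinyl-1,3,2-dioxaborolane
Product: 20 ethyl (2Z)-5-{2-[(2Z)-1-(tert-butyldiphenylsilyloxy)penta-2,4-dien-2-yl]-5-isopropyl-3,4,6-trimethoxyphenyl}-2-methylpent-2-enoate (arene trans to the vinyl group on C10=C1)
Conditions: PdCl2(dppf) (5 mol%), K3PO4, THF/H2O (10:1), 50 °C
Reagents that add atoms: none
Why: Suzuki–Miyaura coupling with retention of the vinyl iodide geometry; the mild phosphate base leaves the Z-enoate alone, and the diene is made only one step before it is used.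

Step 11
Reactants: 20 triene as above
Product: 21 ethyl (4S,5R,10R)-20-(tert-butyldiphenylsilyloxy)-11,12,14-trimethoxyabieta-1,8,11,13-tetraen-19-oate (trans-fused; C19 and C20 cis)
Conditions: (S)-1-(2-methylphenyl)-3,3-diphenyltetrahydro-1H,3H-pyrrolo[1,2-c][1,3,2]oxazaborole (20 mol%), AlBr3 (16 mol%), CH2Cl2, −40 → −20 °C
Reagents that add atoms: none
Why: Proposed new method: the AlBr3-activated chiral oxazaborolidine binds the ester carbonyl of 20 and lowers the enoate LUMO enough for a concerted, asynchronous [4+2] addition (C5–C10 bonding ahead of C3–C4) well below the temperature at which a C20 hydrogen would migrate to C3 by a 1,5-shift; the closest known reaction types are the Lewis acid catalysed type 1 intramolecular Diels–Alder reaction of benzo-tethered 1,7,9-decatrienes to hydrophenanthrenes and the enantioselective Diels–Alder reaction of simple enoates under AlBr3-activated oxazaborolidines, neither shown for a (Z)-2-methyl enoate adding to a fully substituted diene terminus. Ring A is the cycloadduct ring, formed suprafacially on diene and dienophile; ring B closes as the six-membered tether ring through the C5–C10 bond with the tether exo. C4 is controlled by the Z geometry of the enoate, which keeps C19 cis to C6; C5 and C10 are controlled relative to each other by the fusion mode, and in the trans-fused adduct C6, and therefore C19, lies on the same face of ring A as C20. The step needs the tether-exo, ester-exo transition state, against the usual endo preference of a complexed carbonyl group. Two features of 20 speak for it: the ester is twisted out of the enoate plane by the cis C6 methylene and the C18 methyl group, so it has little secondary overlap to gain and, once complexed, is the bulkiest group on C4, which the exo position accommodates; and in the developing half-chair of ring B the benzylic C10 must place either the flat C1–H or the CH2OSi group beside the C11 methoxy group, the former being the arrangement that leads to trans fusion. The absolute sense (addition to the C4 Si, C5 Si face, giving 4S,5R,10R) is not secured by the achiral substrate and rests entirely on the chiral Lewis acid; if the (S)-catalyst favours the other face, its (R)-antipode is used.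

Step 12
Reactants: 21 cycloadduct as above
Product: 22 ethyl (4S,5R,10R)-20-(tert-butyldiphenylsilyloxy)-11,12,14-trimethoxyabieta-8,11,13-trien-19-oate
Conditions: H2 (1 atm), Pd/C (10%), EtOAc, 25 °C
Reagents that add atoms: none
Why: Heterogeneous hydrogenation of the only non-aromatic alkene (cis-disubstituted C1=C2); no stereocentre is formed, and the silyl ether, ester and aryl ethers are inert.

Step 13
Reactants: 22 saturated silyl ether ester as above
Product: 24 (4S,5R,10R)-11,12,14-trimethoxyabieta-8,11,13-trien-19,20-olide, via hydroxy ester 23 (not isolated)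
Conditions: Bu4NF, THF, 25 → 50 °C
Reagents that add atoms: none
Why: Fluoride desilylation followed by intramolecular transesterification; the C20 alkoxide and the C19 ester are 1,3-diaxial on ring A, so the δ-lactone closes readily, and its formation confirms the C4/C10 relationship.

Step 14
Reactants: 24 lactone as above
Product: 25 (4S,5R,10R)-11,12,14-trimethoxyabieta-6,8,11,13-tetraen-19,20-olide
Conditions: DDQ, 1,4-dioxane (dry), 100 °C
Reagents that add atoms: none
Why: Benzylic dehydrogenation with DDQ: hydride abstraction from C7 gives a cation stabilised by the C12 and C14 methoxy groups, which loses H6. C10 is quaternary, so ring B cannot aromatise, and C5 keeps its configuration.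

Step 15
Reactants: 25 6,7-ene lactone as above
Product: 26 (4S,5R,10R)-12-methoxy-11,14-dioxoabieta-6,8,12-trien-19,20-olide
Conditions: (NH4)2Ce(NO3)6, MeCN/H2O (3:1), 0 °C
Reagents that add atoms: water, O
Why: Oxidative demethylation of the para-related C11 and C14 methyl ethers gives the 1,4-quinone; the C12 methoxy group stays as a vinylogous ester.

Step 16
Reactants: 26 methoxyquinone as above
Product: 27 (4S,5R,10R)-12-hydroxy-11,14-dioxoabieta-6,8,12-trien-19,20-olide
Conditions: 2 M aq. H2SO4, 1,4-dioxane, 70 °C
Reagents that add atoms: water, O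
Why: Acid-catalysed addition–elimination at C12 (hydrolysis of a vinylogous ester); acid is used so that H5, vinylogously acidic through C6=C7 and the quinone, is not removed and the lactone stays closed.

Step 17
Reactants: 27 hydroxyquinone as above
Product: 28 (4S,5R,10R)-12-acetoxy-11,14-dioxoabieta-6,8,12-trien-19,20-olide (target)
Conditions: Ac2O, pyridine, CH2Cl2, 0 → 25 °C
Reagents that add atoms: acetic anhydride, CC(=O)OC(C)=O
Why: O-acylation of the acidic hydroxyquinone hydroxyl under mild base; no other nucleophilic site is present.

## Compound list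

1 | 1,2,4-trimethoxybenzene | COc1ccc(OC)c(OC)c1 | starting material
2 | acetone | CC(C)=O | starting material
3 | (2,3,6-trimethoxyphenyl)lithium | [Li]c1c(OC)c(OC)ccc1OC | intermediate
4 | 2-(2,3,6-trimethoxyphenyl)propan-2-ol | CC(C)(O)c1c(OC)c(OC)ccc1OC | intermediate
5 | 2-isopropyl-1,3,4-trimethoxybenzene | CC(C)c1c(OC)c(OC)ccc1OC | intermediate
6 | 1-bromo-3-isopropyl-2,4,5-trimethoxybenzene | CC(C)c1c(OC)c(OC)cc(Br)c1OC | intermediate
7 | [2-(1,3-dioxolan-2-yl)ethyl]zinc bromide | Br[Zn]CCC1OCCO1 | starting material
8 | 2-[2-(3-isopropyl-2,4,5-trimethoxyphenyl)ethyl]-1,3-dioxolane | CC(C)c1c(OC)c(OC)cc(CCC2OCCO2)c1OC | intermediate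
9 | 2-[2-(2-bromo-5-isopropyl-3,4,6-trimethoxyphenyl)ethyl]-1,3-dioxolane | CC(C)c1c(OC)c(OC)c(Br)c(CCC2OCCO2)c1OC | intermediate
10 | prop-2-yn-1-ol | C#CCO | starting material
11 | {2-[2-(1,3-dioxolan-2-yl)ethyl]-4-isopropyl-3,5,6-trimethoxyphenyl}magnesium bromide | CC(C)c1c(OC)c(OC)c([Mg]Br)c(CCC2OCCO2)c1OC | intermediate
12 | bromomagnesium prop-2-yn-1-olate | C#CCO[Mg]Br | intermediate
13 | 4-{2-[2-(1,3-dioxolan-2-yl)ethyl]-4-isopropyl-3,5,6-trimethoxyphenyl}-2,5-dihydro-1,2-oxamagnesole | CC(C)c1c(OC)c(OC)c(C2=C[Mg]OC2)c(CCC2OCCO2)c1OC | intermediate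
14 | (2Z)-2-{2-[2-(1,3-dioxolan-2-yl)ethyl]-4-isopropyl-3,5,6-trimethoxyphenyl}-3-iodoprop-2-en-1-ol | CC(C)c1c(OC)c(OC)c(/C(CO)=C/I)c(CCC2OCCO2)c1OC | intermediate
15 | tert-butyl{[(2Z)-2-{2-[2-(1,3-dioxolan-2-yl)ethyl]-4-isopropyl-3,5,6-trimethoxyphenyl}-3-iodoprop-2-en-1-yl]oxy}diphenylsilane | CC(C)c1c(OC)c(OC)c(/C(CO[Si](c2ccccc2)(c2ccccc2)C(C)(C)C)=C/I)c(CCC2OCCO2)c1OC | intermediate
16 | 3-{2-[(1Z)-3-(tert-butyldiphenylsilyloxy)-1-iodoprop-1-en-2-yl]-5-isopropyl-3,4,6-trimethoxyphenyl}propanal | CC(C)c1c(OC)c(OC)c(/C(CO[Si](c2ccccc2)(c2ccccc2)C(C)(C)C)=C/I)c(CCC=O)c1OC | intermediate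
17 | ethyl 2-[bis(2,2,2-trifluoroethoxy)phosphoryl]propanoate | CCOC(=O)C(C)P(=O)(OCC(F)(F)F)OCC(F)(F)F | starting material
18 | ethyl (2Z)-5-{2-[(1Z)-3-(tert-butyldiphenylsilyloxy)-1-iodoprop-1-en-2-yl]-5-isopropyl-3,4,6-trimethoxyphenyl}-2-methylpent-2-enoate | CC(C)c1c(OC)c(OC)c(/C(CO[Si](c2ccccc2)(c2ccccc2)C(C)(C)C)=C/I)c(CC/C=C(/C)C(=O)OCC)c1OC | intermediate
19 | 4,4,5,5-tetramethyl-2-vinyl-1,3,2-dioxaborolane | C=CB1OC(C)(C)C(C)(C)O1 | starting material
20 | ethyl (2Z)-5-{2-[(2Z)-1-(tert-butyldiphenylsilyloxy)penta-2,4-dien-2-yl]-5-isopropyl-3,4,6-trimethoxyphenyl}-2-methylpent-2-enoate | COc1c(C(C)C)c(OC)c(CC/C=C(/C)C(=O)OCC)c(c1OC)/C(CO[Si](c1ccccc1)(c1ccccc1)C(C)(C)C)=C/C=C | intermediate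
21 | ethyl (4S,5R,10R)-20-(tert-butyldiphenylsilyloxy)-11,12,14-trimethoxyabieta-1,8,11,13-tetraen-19-oate | COc1c(C(C)C)c(OC)c2c(c1OC)[C@@]1(CO[Si](c3ccccc3)(c3ccccc3)C(C)(C)C)C=CC[C@](C)(C(=O)OCC)[C@@H]1CC2 | intermediate
22 | ethyl (4S,5R,10R)-20-(tert-butyldiphenylsilyloxy)-11,12,14-trimethoxyabieta-8,11,13-trien-19-oate | COc1c(C(C)C)c(OC)c2c(c1OC)[C@@]1(CO[Si](c3ccccc3)(c3ccccc3)C(C)(C)C)CCC[C@](C)(C(=O)OCC)[C@@H]1CC2 | intermediate
23 | ethyl (4S,5R,10R)-20-hydroxy-11,12,14-trimethoxyabieta-8,11,13-trien-19-oate | COc1c(C(C)C)c(OC)c2c(c1OC)[C@@]1(CO)CCC[C@](C)(C(=O)OCC)[C@@H]1CC2 | intermediate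
24 | (4S,5R,10R)-11,12,14-trimethoxyabieta-8,11,13-trien-19,20-olide | COc1c(C(C)C)c(OC)c2c(c1OC)[C@]13CCC[C@](C)(C(=O)OC1)[C@@H]3CC2 | intermediate
25 | (4S,5R,10R)-11,12,14-trimethoxyabieta-6,8,11,13-tetraen-19,20-olide | COc1c(C(C)C)c(OC)c2c(c1OC)[C@]13CCC[C@](C)(C(=O)OC1)[C@@H]3C=C2 | intermediate
26 | (4S,5R,10R)-12-methoxy-11,14-dioxoabieta-6,8,12-trien-19,20-olide | COC1=C(C(C)C)C(=O)C2=C(C1=O)[C@]13CCC[C@](C)(C(=O)OC1)[C@@H]3C=C2 | intermediate
27 | (4S,5R,10R)-12-hydroxy-11,14-dioxoabieta-6,8,12-trien-19,20-olide | OC1=C(C(C)C)C(=O)C2=C(C1=O)[C@]13CCC[C@](C)(C(=O)OC1)[C@@H]3C=C2 | intermediate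
28 | (4S,5R,10R)-12-acetoxy-11,14-dioxoabieta-6,8,12-trien-19,20-olide | CC(=O)OC1=C(C(C)C)C(=O)C2=C(C1=O)[C@]13CCC[C@](C)(C(=O)OC1)[C@@H]3C=C2 | target

## Step count and least certain steps

Total: 17 steps. Longest linear sequence: 17 steps, from 1.

**Step 11 (key step).**
- **What may go wrong.** The most likely failure is closure through the ester-endo, tether-endo mode, the usual course for Z-dienophiles under Lewis acid activation. That gives a cis-fused adduct with C19 anti to C20, which cannot lactonise. The twisted, hindered enoate may also bind the Lewis acid poorly. Slow turnover would then let other processes take over: ionisation of the dienylic C20–O bond, protonation and oligomerisation of the electron-rich diene, or Z-to-E isomerisation of the enoate. Facial discrimination by the catalyst on a 2-methyl Z-enoate may also be poor.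
- **Fallback.** The fallback sets out from 20 and replaces both the Lewis acid and the asymmetric induction. Triene 20 is cyclised without catalyst, either in toluene at 150–170 °C with a radical inhibitor or at 12–15 kbar and 40–60 °C, where pressure favours cycloaddition over the 1,5-hydrogen shift. Without a complexed carbonyl, both fusion modes are expected. The trans-fused racemate is separated from the cis-fused isomer by chromatography and resolved on a chiral stationary phase into 21 and its enantiomer, ethyl (4R,5S,10S)-20-(tert-butyldiphenylsilyloxy)-11,12,14-trimethoxyabieta-1,8,11,13-tetraen-19-oate F1. The route is rejoined at 21.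

**Step 6.**
- **What may go wrong.** The aryl Grignard reagent 11 has two ortho substituents, so carbometalation may be slow. Competing deprotonation of the alkyne C–H of 12, which returns 8, and copper-mediated homocoupling would waste the advanced arene.
- **Fallback.** The fallback sets out from 9 through its Grignard reagent 11 and takes the diene geometry from a ring. The steps are:
  - ZnCl2 converts 11 into {2-[2-(1,3-dioxolan-2-yl)ethyl]-4-isopropyl-3,5,6-trimethoxyphenyl}zinc chloride F2.
  - Negishi coupling of F2 with commercial 4-bromofuran-2(5H)-one (Pd2(dba)3, SPhos, THF) gives the 4-arylfuran-2(5H)-one F3.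
  - i-Bu2AlH at −78 °C gives the 4-aryl-2,5-dihydrofuran-2-ol F4, used at once to avoid dehydration to the furan.
  - Wittig methylenation (Ph3PCH3Br, KOt-Bu, THF) opens F4 to the (2Z)-2-arylpenta-2,4-dien-1-ol F5, in which C20 and C2 are cis because they came from the ring.
  - Silylation gives the TBDPS ether F6.
  - Pyridinium p-toluenesulfonate in wet acetone frees the aldehyde 3-{2-[(2Z)-1-(tert-butyldiphenylsilyloxy)penta-2,4-dien-2-yl]-5-isopropyl-3,4,6-trimethoxyphenyl}propanal F7.
  - Still–Gennari olefination of F7 with 17 rejoins the route at 20.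

**Step 14.**
- **What may go wrong.** All three methoxy groups are twisted out of the ring plane by their neighbours, so hydride abstraction from C7 may be slow. Prolonged heating invites oxygenation at C7 by traces of water or attack at the isopropyl methine.
- **Fallback.** The fallback sets out from 24 and installs the alkene by oxidation, reduction and elimination. Benzylic oxidation (CrO3, 3,5-dimethylpyrazole, CH2Cl2, −20 °C) gives (4S,5R,10R)-11,12,14-trimethoxy-7-oxoabieta-8,11,13-trien-19,20-olide F8. NaBH4 in MeOH at 0 °C gives the 7-hydroxy lactone F9. Dehydration with p-toluenesulfonic acid in toluene at 80 °C rejoins the route at 25.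

**Step 16 (with step 15).**
- **What may go wrong.** In step 15, oxidation may go partly towards the ortho-quinone. In step 16, hydrolysis at C12 may be slow because the isopropyl group and the C11 carbonyl shield it. Forcing conditions invite conjugate addition of water to the ene-quinone or acid-promoted migration of the C6=C7 alkene.
- **Fallback.** The fallback sets out from 25 and removes all three methyl groups before oxidation. BBr3 in CH2Cl2 at −78 → 0 °C gives (4S,5R,10R)-11,12,14-trihydroxyabieta-6,8,11,13-tetraen-19,20-olide F10. This hydroxyhydroquinone is oxidised by air, or by Ag2O in Et2O, directly to the hydroxyquinone. The route is rejoined at 27 without passing through 26.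

## Further compounds

F1 | step 11 | ethyl (4R,5S,10S)-20-(tert-butyldiphenylsilyloxy)-11,12,14-trimethoxyabieta-1,8,11,13-tetraen-19-oate | COc1c(C(C)C)c(OC)c2c(c1OC)[C@]1(CO[Si](c3ccccc3)(c3ccccc3)C(C)(C)C)C=CC[C@@](C)(C(=O)OCC)[C@H]1CC2
F2 | step 6 | {2-[2-(1,3-dioxolan-2-yl)ethyl]-4-isopropyl-3,5,6-trimethoxyphenyl}zinc chloride | CC(C)c1c(OC)c(OC)c([Zn]Cl)c(CCC2OCCO2)c1OC
F3 | step 6 | 4-{2-[2-(1,3-dioxolan-2-yl)ethyl]-4-isopropyl-3,5,6-trimethoxyphenyl}furan-2(5H)-one | CC(C)c1c(OC)c(OC)c(C2=CC(=O)OC2)c(CCC2OCCO2)c1OC
F4 | step 6 | 4-{2-[2-(1,3-dioxolan-2-yl)ethyl]-4-isopropyl-3,5,6-trimethoxyphenyl}-2,5-dihydrofuran-2-ol | CC(C)c1c(OC)c(OC)c(C2=CC(O)OC2)c(CCC2OCCO2)c1OC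
F5 | step 6 | (2Z)-2-{2-[2-(1,3-dioxolan-2-yl)ethyl]-4-isopropyl-3,5,6-trimethoxyphenyl}penta-2,4-dien-1-ol | CC(C)c1c(OC)c(OC)c(/C(CO)=C/C=C)c(CCC2OCCO2)c1OC
F6 | step 6 | tert-butyl{[(2Z)-2-{2-[2-(1,3-dioxolan-2-yl)ethyl]-4-isopropyl-3,5,6-trimethoxyphenyl}penta-2,4-dien-1-yl]oxy}diphenylsilane | CC(C)c1c(OC)c(OC)c(/C(CO[Si](c2ccccc2)(c2ccccc2)C(C)(C)C)=C/C=C)c(CCC2OCCO2)c1OC
F7 | step 6 | 3-{2-[(2Z)-1-(tert-butyldiphenylsilyloxy)penta-2,4-dien-2-yl]-5-isopropyl-3,4,6-trimethoxyphenyl}propanal | CC(C)c1c(OC)c(OC)c(/C(CO[Si](c2ccccc2)(c2ccccc2)C(C)(C)C)=C/C=C)c(CCC=O)c1OC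
F8 | step 14 | (4S,5R,10R)-11,12,14-trimethoxy-7-oxoabieta-8,11,13-trien-19,20-olide | COc1c(C(C)C)c(OC)c2c(c1OC)[C@]13CCC[C@](C)(C(=O)OC1)[C@@H]3CC2=O
F9 | step 14 | (4S,5R,10R)-7-hydroxy-11,12,14-trimethoxyabieta-8,11,13-trien-19,20-olide (C7 epimers) | COc1c(C(C)C)c(OC)c2c(c1OC)[C@]13CCC[C@](C)(C(=O)OC1)[C@@H]3CC2O
F10 | step 16 | (4S,5R,10R)-11,12,14-trihydroxyabieta-6,8,11,13-tetraen-19,20-olide | Oc1c(C(C)C)c(O)c2c(c1O)[C@]13CCC[C@](C)(C(=O)OC1)[C@@H]3C=C2
A1 | alternative 1 | (4S,5R,10R)-11,14-dihydroxy-12-isopropoxyabieta-6,8,11,13-tetraen-19,20-olide | CC(C)Oc1c(C(C)C)c(O)c2c(c1O)[C@]13CCC[C@](C)(C(=O)OC1)[C@@H]3C=C2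
A2 | alternative 1 | 3-isopropoxy-4-isopropylcyclobut-3-ene-1,2-dione | CC(C)OC1=C(C(C)C)C(=O)C1=O
A3 | alternative 1 | ring A–ring B lactone with C9 iodide and C6=C7, C8=C9 alkenes (C9 dienyl iodide) | C2=C(I)[C@]13CCC[C@](C)(C(=O)OC1)[C@@H]3C=C2
A4 | alternative 2 | bridged cyclopentanone linking C4 and C10 through C19 and C20 on the 11,12,14-trimethoxyabieta-8,11,13-triene skeleton | COc1c(C(C)C)c(OC)c2c(c1OC)[C@]13CCC[C@](C)(C(=O)C1)[C@@H]3CC2
A5 | alternative 2 | C19 diazomethyl ketone of the trans-fused 20-nor tricycle with C10–H | COc1c(C(C)C)c(OC)c2c(c1OC)[C@H]1CCC[C@](C)(C(=O)C=[N+]=[N-])[C@@H]1CC2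
A6 | alternative 3 | ring A cyclohexane with aryl and allyl ester on C10, geminal methyl esters on C4 and the tert-butyl acetate arm on C5 | COc1c(C(C)C)c(OC)cc(c1OC)[C@@]1(C(=O)OCC=C)CCCC(C(=O)OC)(C(=O)OC)[C@@H]1CC(=O)OC(C)(C)C
A7 | alternative 3 | allyl (4-isopropyl-2,3,5-trimethoxyphenyl)acetate | C=CCOC(=O)Cc1cc(OC)c(C(C)C)c(OC)c1OC
A8 | alternative 3 | dimethyl 2-[(1E)-3-tert-butoxy-3-oxoprop-1-en-1-yl]-2-(3-iodopropyl)malonate | COC(=O)C(CCCI)(/C=C/C(=O)OC(C)(C)C)C(=O)OC
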